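Everything rests on disconnecting the O1–C6 bond of the 1,2-dioxane ring (C1 acid carbon, C2 methyl-bearing carbon, C3–C6 ring carbons, O2 on C3, O1 on C6, chain C1', C2' … from C6). The feature exploited is the fully substituted ring carbon C6, which the terminal oxygen of a C3 hydroperoxide reaches in a six-membered closure once C6 and C1' are tied into an epoxide of defined configuration. One acid-promoted operation then forms O1–C6, closes the dioxane and sets C6 by inversion. The precursor is an acyclic (3S)-hydroperoxide with a silyl-protected C1 alcohol and a trisubstituted C6–C1' epoxy alcohol written by Sharpless epoxidation of the geraniol 2,3-alkene.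

Key step: step 12

Remark (stereochemistry): the target is (2S,3S,6S). Hydroperoxide 16 and dioxane diol 17 as drawn below map onto it without change. C2 and C3 carry over directly. C6 of 17 has the target geometry; its descriptor reads R at that stage only because the diol arm outranks C5. The epoxide of 16 has the sense of (2S,3S)-epoxygeraniol, which calls for L-(+)-diethyl tartrate.

Remark (handling): all compounds from 12 onward are peroxides; they should be kept cold, not concentrated to dryness on scale, and handled behind a shield.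

Step 1
Reactants: 1 geraniol
Product: 2 1-({[(2E)-3,7-dimethylocta-2,6-dien-1-yl]oxy}methyl)-4-methoxybenzene (geranyl 4-methoxybenzyl ether)
Conditions: NaH, 4-methoxybenzyl chloride, n-Bu4NI (cat.), THF/DMF, 0 °C → rt
Reagents that add atoms: 4-methoxybenzyl chloride, COc1ccc(CCl)cc1
Why: Williamson ether synthesis: the sodium alkoxide of the primary allylic alcohol should displace chloride from the benzylic halide (iodide catalysis) without touching either alkene, giving an ether that withstands every step until its oxidative removal in step 9.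

Step 2
Reactants: 2 geranyl 4-methoxybenzyl ether
Product: 4 (4E)-6-(4-methoxybenzyloxy)-4-methylhex-4-enal, via 6,7-epoxide 3 (not isolated)
Conditions: mCPBA (1.05 equiv), CH2Cl2, −20 → 0 °C; then H5IO6, THF/H2O, 0 °C
Reagents that add atoms: 3-chloroperbenzoic acid, OOC(=O)c1cccc(Cl)c1
Why: Prilezhaev epoxidation should pick the electron-rich distal trisubstituted alkene (the 2,3-alkene is deactivated by the allylic ether oxygen), and periodic acid then hydrolyses the epoxide and cleaves the glycol (Malaprade cleavage) to the aldehyde whose carbonyl carbon becomes C3.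

Step 3
Reactants: 5 (S)-4-benzyl-3-propanoyl-1,3-oxazolidin-2-one; 4 (4E)-6-(4-methoxybenzyloxy)-4-methylhex-4-enal
Product: 7 (4S)-4-benzyl-3-[(2S,3R,6E)-3-hydroxy-8-(4-methoxybenzyloxy)-2,6-dimethyloct-6-enoyl]-1,3-oxazolidin-2-one, via Z-dibutylboron enolate 6 (not isolated)
Conditions: n-Bu2BOTf, i-Pr2NEt, CH2Cl2, 0 °C; then 4, −78 → 0 °C; then pH 7 buffer, MeOH, 30% H2O2, 0 °C
Reagents that add atoms: none
Why: Evans syn-aldol reaction: the Z-boron enolate should react through a closed Zimmerman–Traxler chair with the auxiliary carbonyl turned away from the enolate oxygen, so the aldehyde is taken up on the face remote from the benzyl group, which sets C2 as in the target and C3 with the hydroxyl that is inverted in step 7.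

Step 4
Reactants: 7 aldol adduct
Product: 8 (2R,3R,6E)-8-(4-methoxybenzyloxy)-2,6-dimethyloct-6-ene-1,3-diol
Conditions: LiBH4, MeOH (1 equiv), THF, 0 °C
Reagents that add atoms: none
Why: Reductive cleavage of the N-acyloxazolidinone by borohydride at the more electrophilic exocyclic carbonyl should release C1 as a primary alcohol (so that the later C3 leaving group has no β-carbonyl and cannot eliminate by E1cB) without touching C2 or C3.

Step 5
Reactants: 8 diol
Product: 9 (2R,3R,6E)-1-[(tert-butyldiphenylsilyl)oxy]-8-(4-methoxybenzyloxy)-2,6-dimethyloct-6-en-3-ol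
Conditions: TBDPSCl (1.05 equiv), imidazole, CH2Cl2, 0 °C
Reagents that add atoms: tert-butyl(chloro)diphenylsilane, CC(C)(C)[Si](Cl)(c1ccccc1)c1ccccc1
Why: Chemoselective silylation: the bulky chlorosilane/imidazole pair should react at the primary hydroxyl far faster than at the hindered secondary one, leaving C3–OH free.

Step 6
Reactants: 9 secondary alcohol
Product: 10 (2R,3R,6E)-1-[(tert-butyldiphenylsilyl)oxy]-8-(4-methoxybenzyloxy)-2,6-dimethyloct-6-en-3-yl methanesulfonate
Conditions: MsCl, Et3N, CH2Cl2, 0 °C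
Reagents that add atoms: methanesulfonyl chloride, CS(=O)(=O)Cl
Why: Sulfonylation of the secondary alcohol (mesylation through sulfene) should convert C3–OH into a leaving group with retention, since the C–O bond is not broken.

Step 7
Reactants: 10 mesylate; 11 hydrogen peroxide
Product: 12 tert-butyl{[(2R,3S,6E)-3-hydroperoxy-8-(4-methoxybenzyloxy)-2,6-dimethyloct-6-en-1-yl]oxy}diphenylsilane
Conditions: 50% aq. H2O2 (large excess), KOH, MeOH/THF, 0 °C → rt
Reagents that add atoms: hydrogen peroxide (11), OO
Why: SN2 perhydrolysis of a secondary sulfonate: the hydroperoxide anion, an α-effect nucleophile, should displace mesylate with inversion, turning the aldol configuration at C3 into the (3S)-hydroperoxide of the target, while the aryl-methyl and silyl ethers tolerate cold methanolic KOH.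

Step 8
Reactants: 12 hydroperoxide
Product: 13 tert-butyl{[(2R,3S,6E)-8-(4-methoxybenzyloxy)-3-[(2-methoxypropan-2-yl)peroxy]-2,6-dimethyloct-6-en-1-yl]oxy}diphenylsilane
Conditions: 2-methoxypropene, PPTS (cat.), CH2Cl2, 0 °C
Reagents that add atoms: 2-methoxypropene, COC(C)=C
Why: Acid-catalysed addition of the hydroperoxide O–H across the enol ether should give the monoperoxyketal, which masks the OOH so that it can neither bind titanium nor act as an uncontrolled oxidant in step 10.

Step 9
Reactants: 13 peroxyketal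
Product: 14 (2E,6S,7R)-8-[(tert-butyldiphenylsilyl)oxy]-6-[(2-methoxypropan-2-yl)peroxy]-3,7-dimethyloct-2-en-1-ol
Conditions: DDQ, CH2Cl2/pH 7 phosphate buffer, 0 °C
Reagents that add atoms: none
Why: Oxidative cleavage of the 4-methoxybenzyl ether: DDQ should abstract hydride from the electron-rich benzylic position and the oxocarbenium ion is hydrolysed, the buffer sparing the acid-labile peroxyketal and the silyl ether.

Step 10
Reactants: 14 allylic alcohol
Product: 15 [(2S,3S)-3-{(3S,4R)-5-[(tert-butyldiphenylsilyl)oxy]-3-[(2-methoxypropan-2-yl)peroxy]-4-methylpentyl}-3-methyloxiran-2-yl]methanol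
Conditions: Ti(OiPr)4, L-(+)-diethyl tartrate, t-BuOOH (anhydrous, in decane), 4 Å molecular sieves, CH2Cl2, −20 °C; non-acidic work-up (H2O, then NaOH/brine)
Reagents that add atoms: tert-butyl hydroperoxide, CC(C)(C)OO
Why: Katsuki–Sharpless asymmetric epoxidation: the titanium tartrate complex should deliver oxygen to one face of the (E)-allylic alcohol under reagent control, in the sense that converts geraniol into (2S,3S)-epoxygeraniol with the L-(+)-tartrate, so C6 and C1' are written independently of the remote C2 and C3 centres.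

Step 11
Reactants: 15 masked epoxy alcohol
Product: 16 [(2S,3S)-3-{(3S,4R)-5-[(tert-butyldiphenylsilyl)oxy]-3-hydroperoxy-4-methylpentyl}-3-methyloxiran-2-yl]methanol
Conditions: PPTS (cat.), MeOH, 0 °C
Reagents that add atoms: none
Why: Acid-catalysed transketalisation with methanol should release the hydroperoxide under conditions too mild to open the epoxy alcohol intermolecularly, and any ring closure that already starts here leads to the same product as step 12.

Step 12
Reactants: 16 hydroperoxy epoxy alcohol
Product: 17 (1S)-1-{(3R,6S)-6-[(2R)-1-[(tert-butyldiphenylsilyl)oxy]propan-2-yl]-3-methyl-1,2-dioxan-3-yl}ethane-1,2-diol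
Conditions: 10-camphorsulfonic acid (0.2 equiv), CH2Cl2, 0 °C → rt
Reagents that add atoms: none
Why: The sulfonic acid activates the epoxide oxygen by protonation, and the terminal oxygen of the C3 hydroperoxide attacks C6 from the side opposite the breaking C6–O bond in a borderline SN2 opening, which forms O1–C6 and leaves the former epoxide oxygen as the C1' hydroxyl. The closest known reaction type is the acid-promoted intramolecular opening of epoxides by hydroperoxides to cyclic peroxides, together with the acid-catalysed perhydrolysis of trisubstituted epoxides at their tertiary carbon. The 1,2-dioxane closes in a 6-exo-tet mode. C6 is set by stereospecific inversion of the configuration installed by the L-(+)-tartrate epoxidation of the (E)-alkene, independently of C3, while C1' is retained. The step needs attack at C6 and not at C1'; this is secured because C6 is the tertiary carbon that best carries positive charge, whereas attack at C1' would be a seven-membered closure at a carbon made electron-poor by the adjacent hydroxymethyl group. A non-nucleophilic solvent and low temperature should keep the opening tight, so that no free cation erodes the invertive course and no external nucleophile competes.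

Step 13
Reactants: 17 dioxane diol
Product: 18 (3R,6S)-6-[(2R)-1-[(tert-butyldiphenylsilyl)oxy]propan-2-yl]-3-methyl-1,2-dioxane-3-carbaldehyde
Conditions: NaIO4, THF/pH 7 buffer, 0 °C → rt
Reagents that add atoms: none
Why: Malaprade glycol cleavage through a cyclic periodate ester should excise the hydroxymethyl carbon as formaldehyde and leave C1' as an aldehyde on the quaternary, non-enolisable C6, the dialkyl peroxide being inert to periodate.

Step 14
Reactants: 19 (2E,6E)-farnesyl bromide
Product: 20 triphenyl[(2E,6E)-3,7,11-trimethyldodeca-2,6,10-trien-1-yl]phosphonium bromide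
Conditions: PPh3, toluene, rt, dark
Reagents that add atoms: triphenylphosphine, c1ccc(cc1)P(c1ccccc1)c1ccccc1
Why: Quaternisation of triphenylphosphine by SN2 attack on the primary allylic bromide should give the Wittig salt with both (E)-alkenes unchanged.

Step 15
Reactants: 20 farnesyltriphenylphosphonium bromide; 18 dioxane aldehyde
Product: 22 tert-butyl{(2R)-2-[(3S,6R)-6-methyl-6-[(3E,7E)-4,8,12-trimethyltrideca-1,3,7,11-tetraen-1-yl]-1,2-dioxan-3-yl]propoxy}diphenylsilane (1E/1Z mixture), via farnesylidenetriphenylphosphorane 21 (not isolated)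
Conditions: NaN(SiMe3)2, THF, −78 °C; then 18, −78 → 0 °C
Reagents that add atoms: none
Why: Wittig olefination: the semi-stabilised allylic ylide, generated cold with a non-nucleophilic amide base so that its own 2,3-alkene keeps the (E)-geometry, should add to the non-enolisable aldehyde and form the C1'=C2' bond, whose geometry is immaterial because it is saturated in step 16.

Step 16
Reactants: 22 diene
Product: 23 tert-butyl{(2R)-2-[(3S,6S)-6-methyl-6-[(3E,7E)-4,8,12-trimethyltrideca-3,7,11-trien-1-yl]-1,2-dioxan-3-yl]propoxy}diphenylsilane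
Conditions: KO2CN=NCO2K (excess, in portions), AcOH, MeOH/CH2Cl2, 0 °C → rt, stopped when 22 is consumed
Reagents that add atoms: none
Why: Diimide reduction: concerted syn transfer of two hydrogens through a six-membered transition state slows steeply with alkene substitution, so the only 1,2-disubstituted alkene (the C1'=C2' end of the diene) should be saturated before any trisubstituted one, and diimide, unlike metal-catalysed hydrogenation, leaves the O–O bond intact.

Step 17
Reactants: 23 silyl ether
Product: 24 (2R)-2-[(3S,6S)-6-methyl-6-[(3E,7E)-4,8,12-trimethyltrideca-3,7,11-trien-1-yl]-1,2-dioxan-3-yl]propan-1-ol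
Conditions: Bu4NF, AcOH, THF, 0 °C → rt
Reagents that add atoms: none
Why: Fluoride-induced desilylation, driven by Si–F bond formation and buffered with acetic acid so that no free alkoxide can open the dioxane by Kornblum–DeLaMare-type elimination, should free the C1 alcohol.

Step 18
Reactants: 24 primary alcohol
Product: 25 (2S)-2-[(3S,6S)-6-methyl-6-[(3E,7E)-4,8,12-trimethyltrideca-3,7,11-trien-1-yl]-1,2-dioxan-3-yl]propanal
Conditions: Dess–Martin periodinane, NaHCO3, CH2Cl2, 0 °C → rt; used crude
Reagents that add atoms: none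
Why: Dess–Martin oxidation proceeds by ligand exchange at iodine and intramolecular removal of the carbinol hydrogen under buffered, near-neutral conditions, so the β-peroxy aldehyde should form without epimerisation at C2 or β-elimination and is used crude at once.

Step 19
Reactants: 25 aldehyde
Product: 26 (2S)-2-[(3S,6S)-6-methyl-6-[(3E,7E)-4,8,12-trimethyltrideca-3,7,11-trien-1-yl]-1,2-dioxan-3-yl]propanoic acid (CNP0179915.1)
Conditions: NaClO2, NaH2PO4, 2-methyl-2-butene (large excess), t-BuOH/H2O, 0 °C → rt
Reagents that add atoms: sodium chlorite, [Na+].[O-]Cl=O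
Why: Pinnick oxidation: chlorous acid should add to the aldehyde and fragment to the carboxylic acid under mildly acidic conditions that preserve C2 and the peroxide, while 2-methyl-2-butene traps the hypochlorous acid before it can attack the chain alkenes.

Compound list
1 | geraniol | CC(C)=CCC/C(C)=C/CO | starting material
2 | 1-({[(2E)-3,7-dimethylocta-2,6-dien-1-yl]oxy}methyl)-4-methoxybenzene | CC(C)=CCC/C(C)=C/COCc1ccc(OC)cc1 | intermediate
3 | 2-[(3E)-5-(4-methoxybenzyloxy)-3-methylpent-3-en-1-yl]-3,3-dimethyloxirane (racemic at the oxirane carbon) | CC1(C)OC1CC/C(C)=C/COCc1ccc(OC)cc1 | intermediate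
4 | (4E)-6-(4-methoxybenzyloxy)-4-methylhex-4-enal | O=CCC/C(C)=C/COCc1ccc(OC)cc1 | intermediate
5 | (S)-4-benzyl-3-propanoyl-1,3-oxazolidin-2-one | CCC(=O)N1[C@@H](Cc2ccccc2)COC1=O | starting material
6 | Z-dibutylboron enolate of 5 | C/C=C(\OB(CCCC)CCCC)N1[C@@H](Cc2ccccc2)COC1=O | intermediate
7 | (4S)-4-benzyl-3-[(2S,3R,6E)-3-hydroxy-8-(4-methoxybenzyloxy)-2,6-dimethyloct-6-enoyl]-1,3-oxazolidin-2-one | COc1ccc(COC/C=C(C)/CC[C@@H](O)[C@H](C)C(=O)N2[C@@H](Cc3ccccc3)COC2=O)cc1 | intermediate
8 | (2R,3R,6E)-8-(4-methoxybenzyloxy)-2,6-dimethyloct-6-ene-1,3-diol | COc1ccc(COC/C=C(C)/CC[C@@H](O)[C@H](C)CO)cc1 | intermediate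
9 | (2R,3R,6E)-1-[(tert-butyldiphenylsilyl)oxy]-8-(4-methoxybenzyloxy)-2,6-dimethyloct-6-en-3-ol | COc1ccc(COC/C=C(C)/CC[C@@H](O)[C@H](C)CO[Si](c2ccccc2)(c2ccccc2)C(C)(C)C)cc1 | intermediate
10 | (2R,3R,6E)-1-[(tert-butyldiphenylsilyl)oxy]-8-(4-methoxybenzyloxy)-2,6-dimethyloct-6-en-3-yl methanesulfonate | COc1ccc(COC/C=C(C)/CC[C@@H](OS(C)(=O)=O)[C@H](C)CO[Si](c2ccccc2)(c2ccccc2)C(C)(C)C)cc1 | intermediate
11 | hydrogen peroxide | OO | starting material
12 | tert-butyl{[(2R,3S,6E)-3-hydroperoxy-8-(4-methoxybenzyloxy)-2,6-dimethyloct-6-en-1-yl]oxy}diphenylsilane | COc1ccc(COC/C=C(C)/CC[C@H](OO)[C@H](C)CO[Si](c2ccccc2)(c2ccccc2)C(C)(C)C)cc1 | intermediate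
13 | tert-butyl{[(2R,3S,6E)-8-(4-methoxybenzyloxy)-3-[(2-methoxypropan-2-yl)peroxy]-2,6-dimethyloct-6-en-1-yl]oxy}diphenylsilane | COc1ccc(COC/C=C(C)/CC[C@H](OOC(C)(C)OC)[C@H](C)CO[Si](c2ccccc2)(c2ccccc2)C(C)(C)C)cc1 | intermediate
14 | (2E,6S,7R)-8-[(tert-butyldiphenylsilyl)oxy]-6-[(2-methoxypropan-2-yl)peroxy]-3,7-dimethyloct-2-en-1-ol | OC/C=C(C)/CC[C@H](OOC(C)(C)OC)[C@H](C)CO[Si](c1ccccc1)(c1ccccc1)C(C)(C)C | intermediate
15 | [(2S,3S)-3-{(3S,4R)-5-[(tert-butyldiphenylsilyl)oxy]-3-[(2-methoxypropan-2-yl)peroxy]-4-methylpentyl}-3-methyloxiran-2-yl]methanol | OC[C@@H]1O[C@@]1(C)CC[C@H](OOC(C)(C)OC)[C@H](C)CO[Si](c2ccccc2)(c2ccccc2)C(C)(C)C | intermediate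
16 | [(2S,3S)-3-{(3S,4R)-5-[(tert-butyldiphenylsilyl)oxy]-3-hydroperoxy-4-methylpentyl}-3-methyloxiran-2-yl]methanol | OC[C@@H]1O[C@@]1(C)CC[C@H](OO)[C@H](C)CO[Si](c2ccccc2)(c2ccccc2)C(C)(C)C | intermediate
17 | (1S)-1-{(3R,6S)-6-[(2R)-1-[(tert-butyldiphenylsilyl)oxy]propan-2-yl]-3-methyl-1,2-dioxan-3-yl}ethane-1,2-diol | OC[C@H](O)[C@@]1(C)CC[C@@H]([C@H](C)CO[Si](c2ccccc2)(c2ccccc2)C(C)(C)C)OO1 | intermediate
18 | (3R,6S)-6-[(2R)-1-[(tert-butyldiphenylsilyl)oxy]propan-2-yl]-3-methyl-1,2-dioxane-3-carbaldehyde | O=C[C@@]1(C)CC[C@@H]([C@H](C)CO[Si](c2ccccc2)(c2ccccc2)C(C)(C)C)OO1 | intermediate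
19 | (2E,6E)-farnesyl bromide | CC(C)=CCC/C(C)=C/CC/C(C)=C/CBr | starting material
20 | triphenyl[(2E,6E)-3,7,11-trimethyldodeca-2,6,10-trien-1-yl]phosphonium bromide | CC(C)=CCC/C(C)=C/CC/C(C)=C/C[P+](c1ccccc1)(c1ccccc1)c1ccccc1.[Br-] | intermediate
21 | farnesylidenetriphenylphosphorane | CC(C)=CCC/C(C)=C/CC/C(C)=C/C=P(c1ccccc1)(c1ccccc1)c1ccccc1 | intermediate
22 | tert-butyl{(2R)-2-[(3S,6R)-6-methyl-6-[(3E,7E)-4,8,12-trimethyltrideca-1,3,7,11-tetraen-1-yl]-1,2-dioxan-3-yl]propoxy}diphenylsilane (1E/1Z mixture) | CC(C)=CCC/C(C)=C/CC/C(C)=C/C=C[C@@]1(C)CC[C@@H]([C@H](C)CO[Si](c2ccccc2)(c2ccccc2)C(C)(C)C)OO1 | intermediate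
23 | tert-butyl{(2R)-2-[(3S,6S)-6-methyl-6-[(3E,7E)-4,8,12-trimethyltrideca-3,7,11-trien-1-yl]-1,2-dioxan-3-yl]propoxy}diphenylsilane | CC(C)=CCC/C(C)=C/CC/C(C)=C/CC[C@@]1(C)CC[C@@H]([C@H](C)CO[Si](c2ccccc2)(c2ccccc2)C(C)(C)C)OO1 | intermediate
24 | (2R)-2-[(3S,6S)-6-methyl-6-[(3E,7E)-4,8,12-trimethyltrideca-3,7,11-trien-1-yl]-1,2-dioxan-3-yl]propan-1-ol | CC(C)=CCC/C(C)=C/CC/C(C)=C/CC[C@@]1(C)CC[C@@H]([C@H](C)CO)OO1 | intermediate
25 | (2S)-2-[(3S,6S)-6-methyl-6-[(3E,7E)-4,8,12-trimethyltrideca-3,7,11-trien-1-yl]-1,2-dioxan-3-yl]propanal | CC(C)=CCC/C(C)=C/CC/C(C)=C/CC[C@@]1(C)CC[C@@H]([C@H](C)C=O)OO1 | intermediate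
26 | (2S)-2-[(3S,6S)-6-methyl-6-[(3E,7E)-4,8,12-trimethyltrideca-3,7,11-trien-1-yl]-1,2-dioxan-3-yl]propanoic acid | CC(C)=CCC/C(C)=C/CC/C(C)=C/CC[C@@]1(C)CC[C@@H]([C@H](C)C(=O)O)OO1 | target

Total step count: 19.
Longest linear sequence: 18 steps (geraniol 1 to acid 26 through steps 1–13 and 15–19; step 14 is a one-step side branch).

Steps most likely to fail

1. Step 7 (perhydrolysis of the mesylate). Elimination and solvolysis may outrun substitution at the β-branched secondary carbon, and the secondary hydroperoxide formed may be dehydrated to the ketone by the hydroxide. Fallback: set out from alcohol 9, which would be converted (Tf2O, 2,6-lutidine, CH2Cl2, −78 °C) into the secondary triflate F1. This would be displaced at −40 → 0 °C by the potassium salt (KOtBu, THF) of 2-methoxyprop-2-yl hydroperoxide F2, itself obtained by ozonolysis of 2,3-dimethylbut-2-ene in MeOH/CH2Cl2 at −78 °C. This known alkylation of a pre-masked hydroperoxide under anhydrous, cold conditions should proceed with inversion and deliver the peroxyketal directly, so the route is rejoined at 13.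

2. Step 12 (key ring closure). The protonated epoxide may ionise to a tertiary cation, eroding the invertive course or leading to elimination, and the acid may induce rearrangement of the hydroperoxide before it cyclises. Fallback: reverse the order of the two C–O bond formations. Setting out from mesylate 10, DDQ (CH2Cl2/pH 7 buffer) would give the allylic alcohol mesylate F3, and Sharpless epoxidation with L-(+)-diethyl tartrate the epoxy alcohol mesylate F4. Intermolecular perhydrolysis of the epoxide (anhydrous ethereal H2O2, catalytic H3PMo12O40) would then give the tertiary C6 hydroperoxide F5 with inversion at C6. KOtBu/18-crown-6 (THF, 0 °C) should close the ring by intramolecular SN2 displacement of the C3 mesylate (6-exo-tet, inversion at C3), which returns to the route at 17.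

3. Step 15 (Wittig chain attachment). The basic ylide may attack the dioxane (deprotonation at C3–H with O–O scission) or induce fragmentation of the α-peroxy aldehyde, and the delocalised allylic ylide may partly scramble the (E)-geometry of its 2,3-alkene. Fallback: a Julia–Kocienski olefination under Barbier conditions. Setting out from farnesyl bromide 19, 1-phenyl-1H-tetrazole-5-thiol/K2CO3 (acetone) would give the sulfide F6, and H2O2/(NH4)6Mo7O24 (EtOH, 0 °C) the sulfone F7. KN(SiMe3)2 added at −78 °C to a THF solution of F7 and aldehyde 18 keeps the carbanion concentration low and should give the same diene, rejoining the route at 22.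

Further compounds
F1 | step 7 | (2R,3R,6E)-1-[(tert-butyldiphenylsilyl)oxy]-8-(4-methoxybenzyloxy)-2,6-dimethyloct-6-en-3-yl trifluoromethanesulfonate | COc1ccc(COC/C=C(C)/CC[C@@H](OS(=O)(=O)C(F)(F)F)[C@H](C)CO[Si](c2ccccc2)(c2ccccc2)C(C)(C)C)cc1
F2 | step 7 | 2-methoxyprop-2-yl hydroperoxide | COC(C)(C)OO
F3 | step 12 | (2R,3R,6E)-1-[(tert-butyldiphenylsilyl)oxy]-8-hydroxy-2,6-dimethyloct-6-en-3-yl methanesulfonate | OC/C=C(C)/CC[C@@H](OS(C)(=O)=O)[C@H](C)CO[Si](c1ccccc1)(c1ccccc1)C(C)(C)C
F4 | step 12 | (2R,3R)-1-[(tert-butyldiphenylsilyl)oxy]-5-[(2S,3S)-3-(hydroxymethyl)-2-methyloxiran-2-yl]-2-methylpentan-3-yl methanesulfonate | OC[C@@H]1O[C@@]1(C)CC[C@@H](OS(C)(=O)=O)[C@H](C)CO[Si](c2ccccc2)(c2ccccc2)C(C)(C)C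
F5 | step 12 | (2R,3R,6R,7S)-1-[(tert-butyldiphenylsilyl)oxy]-6-hydroperoxy-7,8-dihydroxy-2,6-dimethyloctan-3-yl methanesulfonate | OC[C@H](O)[C@@](OO)(C)CC[C@@H](OS(C)(=O)=O)[C@H](C)CO[Si](c1ccccc1)(c1ccccc1)C(C)(C)C
F6 | step 15 | 1-phenyl-5-{[(2E,6E)-3,7,11-trimethyldodeca-2,6,10-trien-1-yl]sulfanyl}-1H-tetrazole | CC(C)=CCC/C(C)=C/CC/C(C)=C/CSc1nnnn1-c1ccccc1
F7 | step 15 | 1-phenyl-5-{[(2E,6E)-3,7,11-trimethyldodeca-2,6,10-trien-1-yl]sulfonyl}-1H-tetrazole | CC(C)=CCC/C(C)=C/CC/C(C)=C/CS(=O)(=O)c1nnnn1-c1ccccc1
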